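**Retrosynthetic overview**

1. The lactone ring is closed last: O1–C2 is disconnected to a tert-butyl ester on C3 and a free hydroxyl on C8a. The ethyl (C7–O), benzyl (C4'–O) and silyl (C5–O) groups are removed after that.
2. The strategy rests on ring A: oxygens on C5, C7 and C8a alternate with carbon substituents on C4a and C8 and a hydrogen on C6. A vinylketene (C8a, C6, C7, C8) and a siloxyalkyne (C4a, C5) give this pattern in a Danheiser benzannulation, which forms C4a–C8a and C5–C6, closes C8–C8a and leaves the only free hydroxyl on C8a.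
3. Siloxyalkyne: C4 is set by rhodium-catalysed asymmetric conjugate alkynylation of the benzylidene derivative of Meldrum's acid made from 4-(benzyloxy)benzaldehyde; acetylide oxidation and O-silylation follow.
4. Cyclobutenone: [2+2] cycloaddition of ethoxyethyne with a ketene that carries the C8 acyl group as its dioxolane. A free acyl group would give an acylketene, a benzylic carbinol on this trioxygenated ring would ionise in the acid used for lactonisation, and C4 deprotonation of the parent 3-ethoxycyclobutenone would require an antiaromatic cyclobutadienolate.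
5. Ring order: both aryl rings are bought, ring A is formed in step 10, the lactone ring in step 11.

Key step: step 10

Assumption: the (R)-bisphosphine in step 2 is taken to deliver the S adduct; should the first batch show the opposite sense, the (S)-ligand is used with no other change.

**Route**

Step 1
Reactants: 1 4-(benzyloxy)benzaldehyde; 2 2,2-dimethyl-1,3-dioxane-4,6-dione (Meldrum's acid)
Product: 3 5-[4-(benzyloxy)benzylidene]-2,2-dimethyl-1,3-dioxane-4,6-dione
Conditions: pyrrolidine (cat.), AcOH (cat.), PhMe, rt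
Reagents that add atoms: none
Why: Knoevenagel condensation of a non-enolisable aldehyde with the acidic methylene of 2 under iminium catalysis should give the doubly activated alkene, with no stereocentre involved.

Step 2
Reactants: 3 5-[4-(benzyloxy)benzylidene]-2,2-dimethyl-1,3-dioxane-4,6-dione; 4 ethynyltrimethylsilane
Product: 5 5-{(S)-1-[4-(benzyloxy)phenyl]-3-(trimethylsilyl)prop-2-yn-1-yl}-2,2-dimethyl-1,3-dioxane-4,6-dione
Conditions: [Rh(OAc)(C2H4)2]2 (cat.), (R)-3,5-xylyl-MeO-BIPHEP (cat.), 1,4-dioxane/H2O, rt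
Reagents that add atoms: none
Why: Rhodium-catalysed asymmetric conjugate alkynylation, in which an alkynyl complex of monovalent rhodium formed from 4 adds 1,4 to the alkylidene malonate-type acceptor and the chiral bisphosphine selects the face of the benzylidene carbon, should set the future C4 as S.

Step 3
Reactants: 5 5-{(S)-1-[4-(benzyloxy)phenyl]-3-(trimethylsilyl)prop-2-yn-1-yl}-2,2-dimethyl-1,3-dioxane-4,6-dione
Product: 7 (S)-3-[4-(benzyloxy)phenyl]-5-(trimethylsilyl)pent-4-ynoic acid, via malonic acid 6 (not isolated)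
Conditions: DMF/H2O (10:1), 100 °C
Reagents that add atoms: water, O
Why: Neutral hydrolysis of the cyclic acylal to the malonic acid and thermal decarboxylation should give the acid, and the stereocentre, being β to the carboxyl group, is not touched.

Step 4
Reactants: 7 (S)-3-[4-(benzyloxy)phenyl]-5-(trimethylsilyl)pent-4-ynoic acid
Product: 8 tert-butyl (S)-3-[4-(benzyloxy)phenyl]-5-(trimethylsilyl)pent-4-ynoate
Conditions: Cl3CC(=NH)Ot-Bu, CH2Cl2/cyclohexane, rt
Reagents that add atoms: tert-butyl 2,2,2-trichloroacetimidate, CC(C)(C)OC(=N)C(Cl)(Cl)Cl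
Why: O-tert-butylation of a carboxylic acid by the trichloroacetimidate is promoted by the acid itself and is mild enough for the alkynylsilane and the benzyl ether.

Step 5
Reactants: 8 tert-butyl (S)-3-[4-(benzyloxy)phenyl]-5-(trimethylsilyl)pent-4-ynoate
Product: 9 tert-butyl (R)-3-[4-(benzyloxy)phenyl]pent-4-ynoate
Conditions: K2CO3, MeOH, 0 °C → rt
Reagents that add atoms: none
Why: Methoxide-catalysed protodesilylation of the alkynylsilane leaves the tert-butyl ester alone and is too weakly basic to remove the propargylic benzylic hydrogen, so no allene should form; the descriptor becomes R only because ethynyl ranks below aryl, the spatial arrangement being unchanged.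

Step 6
Reactants: 9 tert-butyl (R)-3-[4-(benzyloxy)phenyl]pent-4-ynoate
Product: 12 tert-butyl (S)-3-[4-(benzyloxy)phenyl]-5-[(triisopropylsilyl)oxy]pent-4-ynoate, via lithium acetylide 10 (not isolated), via lithium ynolate 11 (not isolated)
Conditions: n-BuLi (1.0 equiv), THF, −78 °C; t-BuOOLi (from t-BuOOH and LiN(SiMe3)2), −78 → 0 °C; TIPSOTf, −78 → 0 °C
Reagents that add atoms: tert-butyl hydroperoxide, CC(C)(C)OO; triisopropylsilyl trifluoromethanesulfonate, CC(C)[Si](OS(=O)(=O)C(F)(F)F)(C(C)C)C(C)C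
Why: Acetylide oxidation by electrophilic oxygen transfer from lithium tert-butylperoxide gives the lithium ynolate, which the silyl triflate traps on oxygen; the alkyne C–H is removed kinetically before the ester α-hydrogens and the tert-butyl ester resists the nucleophiles present.

Step 7
Reactants: 13 ethyl 3-oxo-5-phenylpentanoate; 14 ethane-1,2-diol
Product: 15 ethyl 2-[2-(2-phenylethyl)-1,3-dioxolan-2-yl]acetate
Conditions: p-TsOH·H2O (cat.), PhH, reflux, azeotropic removal of water
Reagents that add atoms: none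
Why: Acid-catalysed ketalisation of the ketone of a β-keto ester with azeotropic removal of water is standard and leaves the ester untouched.

Step 8
Reactants: 15 ethyl 2-[2-(2-phenylethyl)-1,3-dioxolan-2-yl]acetate
Product: 16 2-[2-(2-phenylethyl)-1,3-dioxolan-2-yl]acetic acid
Conditions: LiOH, THF/H2O, rt; then aq. HCl to pH 4, 0 °C
Reagents that add atoms: lithium hydroxide, [Li+].[OH-]
Why: Saponification proceeds with the dioxolane inert to base, and a cold, mildly acidic work-up keeps the ketal, whose loss would expose a β-keto acid prone to decarboxylation.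

Step 9
Reactants: 16 2-[2-(2-phenylethyl)-1,3-dioxolan-2-yl]acetic acid; 17 ethoxyethyne
Product: 20 3-ethoxy-4-[2-(2-phenylethyl)-1,3-dioxolan-2-yl]cyclobut-2-en-1-one (racemic; the centre is lost later), via acid chloride 18 (not isolated), via ketene 19 (not isolated)
Conditions: Me2C=C(Cl)NMe2 (1.0 equiv), CH2Cl2, 0 °C → rt; then 17 (3 equiv), Et3N (slow addition), rt → 40 °C
Reagents that add atoms: none
Why: The neutral chloroenamine gives the acid chloride without free HCl, dehydrochlorination with Et3N gives the monosubstituted ketene, and its [2+2] cycloaddition with the ynol ether (ketene carbonyl carbon to the unsubstituted alkyne carbon) is the standard route to 4-substituted 3-ethoxycyclobutenones, the bulky ketal substituent slowing ketene dimerisation.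

Step 10
Reactants: 12 tert-butyl (S)-3-[4-(benzyloxy)phenyl]-5-[(triisopropylsilyl)oxy]pent-4-ynoate; 20 3-ethoxy-4-[2-(2-phenylethyl)-1,3-dioxolan-2-yl]cyclobut-2-en-1-one
Product: 25 tert-butyl (S)-3-[4-(benzyloxy)phenyl]-3-{4-ethoxy-2-hydroxy-3-[2-(2-phenylethyl)-1,3-dioxolan-2-yl]-6-[(triisopropylsilyl)oxy]phenyl}propanoate, via vinylketene 21 (not isolated), via vinylcyclobutenone 22 (not isolated), via dienylketene 23 (not isolated), via cyclohexadienone 24 (not isolated)
Conditions: 20 (1.2 equiv) added slowly to 12, PhMe, 80 °C, then 110 °C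
Reagents that add atoms: none
Why: Heating opens cyclobutenone 20 by four-electron electrocyclic ring opening, the ketal-bearing C4 substituent rotating outward, to vinylketene 21, whose carbonyl carbon (future C8a) bonds to the nucleophilic, side-chain-bearing alkyne carbon of 12 (C4a) while the silyloxy-bearing alkyne carbon (C5) bonds to the ketene α-carbon (C6) in a [2+2] cycloaddition that gives 22. Four-electron opening of 22 to dienylketene 23 and six-electron disrotatory electrocyclisation between C8a and C8 give dienone 24, which tautomerises to phenol 25, so that ring A is closed by a 6π electrocyclisation after C4a–C8a and C5–C6 have been made. The closest known reaction type is the Danheiser benzannulation of cyclobutenones with siloxyalkynes to resorcinol monosilyl ethers. No lasting stereocentre is created: the centres at the ring carbon of 20 and 22 and at C8 of 24 are erased on aromatisation, and C4 is carried through unchanged from 12. The step needs regioselectivity in the [2+2] event, which the polarisation of the siloxyalkyne (nucleophilic at the carbon remote from oxygen) secures, and configurational integrity at the propargylic C4, which the neutral, base-free thermal conditions secure. The acyl group on C8 stays masked as the dioxolane, so that no acylketene, which would close to a pyranone, can form.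

Step 11
Reactants: 25 tert-butyl (S)-3-[4-(benzyloxy)phenyl]-3-{4-ethoxy-2-hydroxy-3-[2-(2-phenylethyl)-1,3-dioxolan-2-yl]-6-[(triisopropylsilyl)oxy]phenyl}propanoate
Product: 28 (S)-4-[4-(benzyloxy)phenyl]-7-ethoxy-8-(3-phenylpropanoyl)-5-[(triisopropylsilyl)oxy]chroman-2-one, via hydroxy acid 26 (not isolated), via ketal lactone 27 (not isolated)
Conditions: TFA/CH2Cl2 (1:4), anisole, 0 °C → rt; then H2O, rt
Reagents that add atoms: water, O
Why: Acidolysis of the tert-butyl ester (anisole trapping the tert-butyl cation), acid-catalysed lactonisation onto the only free phenol at C8a (C5–O being silylated, the regiochemistry is unambiguous) and hydrolysis of the ketal should close the lactone ring and unmask the C8 ketone in one flask, the aryl silyl, ethyl and benzyl ethers being stable to TFA at room temperature.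

Step 12
Reactants: 28 (S)-4-[4-(benzyloxy)phenyl]-7-ethoxy-8-(3-phenylpropanoyl)-5-[(triisopropylsilyl)oxy]chroman-2-one
Product: 29 (S)-7-hydroxy-4-(4-hydroxyphenyl)-8-(3-phenylpropanoyl)-5-[(triisopropylsilyl)oxy]chroman-2-one
Conditions: BCl3, C6HMe5, CH2Cl2, −78 °C → rt
Reagents that add atoms: none
Why: BCl3 chelated between the C8 ketone oxygen and the C7 ethoxy oxygen cleaves the ortho ethyl ether, and the benzyl ether is cleaved with pentamethylbenzene as cation scavenger; the silyl ether kept on C5 prevents the lactone from relocating to C5–O should it open, and any silyl loss here converges in step 13.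

Step 13
Reactants: 29 (S)-7-hydroxy-4-(4-hydroxyphenyl)-8-(3-phenylpropanoyl)-5-[(triisopropylsilyl)oxy]chroman-2-one
Product: 30 (S)-5,7-dihydroxy-4-(4-hydroxyphenyl)-8-(3-phenylpropanoyl)chroman-2-one
Conditions: Bu4NF, AcOH (1:1), THF, 0 °C
Reagents that add atoms: none
Why: Fluoride cleaves the aryl silyl ether, and the acetic acid buffer protonates the phenoxide at once, so that the dihydrocoumarin lactone should not be opened.

**Compound list**

1 | 4-(benzyloxy)benzaldehyde | O=Cc1ccc(OCc2ccccc2)cc1 | starting material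
2 | 2,2-dimethyl-1,3-dioxane-4,6-dione (Meldrum's acid) | CC1(C)OC(=O)CC(=O)O1 | starting material
3 | 5-[4-(benzyloxy)benzylidene]-2,2-dimethyl-1,3-dioxane-4,6-dione | CC1(C)OC(=O)C(=Cc2ccc(OCc3ccccc3)cc2)C(=O)O1 | intermediate
4 | ethynyltrimethylsilane | C#C[Si](C)(C)C | starting material
5 | 5-{(S)-1-[4-(benzyloxy)phenyl]-3-(trimethylsilyl)prop-2-yn-1-yl}-2,2-dimethyl-1,3-dioxane-4,6-dione | CC1(C)OC(=O)C([C@@H](c2ccc(OCc3ccccc3)cc2)C#C[Si](C)(C)C)C(=O)O1 | intermediate
6 | 2-{(S)-1-[4-(benzyloxy)phenyl]-3-(trimethylsilyl)prop-2-yn-1-yl}propanedioic acid (formed in the flask) | OC(=O)C(C(=O)O)[C@@H](c1ccc(OCc2ccccc2)cc1)C#C[Si](C)(C)C | intermediate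
7 | (S)-3-[4-(benzyloxy)phenyl]-5-(trimethylsilyl)pent-4-ynoic acid | OC(=O)C[C@@H](c1ccc(OCc2ccccc2)cc1)C#C[Si](C)(C)C | intermediate
8 | tert-butyl (S)-3-[4-(benzyloxy)phenyl]-5-(trimethylsilyl)pent-4-ynoate | CC(C)(C)OC(=O)C[C@@H](c1ccc(OCc2ccccc2)cc1)C#C[Si](C)(C)C | intermediate
9 | tert-butyl (R)-3-[4-(benzyloxy)phenyl]pent-4-ynoate | CC(C)(C)OC(=O)C[C@@H](c1ccc(OCc2ccccc2)cc1)C#C | intermediate
10 | lithium acetylide of 9 (formed in the flask) | CC(C)(C)OC(=O)C[C@@H](c1ccc(OCc2ccccc2)cc1)C#C[Li] | intermediate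
11 | lithium (S)-3-[4-(benzyloxy)phenyl]-5-tert-butoxy-5-oxopent-1-yn-1-olate (lithium ynolate, formed in the flask) | CC(C)(C)OC(=O)C[C@@H](c1ccc(OCc2ccccc2)cc1)C#CO[Li] | intermediate
12 | tert-butyl (S)-3-[4-(benzyloxy)phenyl]-5-[(triisopropylsilyl)oxy]pent-4-ynoate | CC(C)(C)OC(=O)C[C@@H](c1ccc(OCc2ccccc2)cc1)C#CO[Si](C(C)C)(C(C)C)C(C)C | intermediate
13 | ethyl 3-oxo-5-phenylpentanoate | CCOC(=O)CC(=O)CCc1ccccc1 | starting material
14 | ethane-1,2-diol | OCCO | starting material
15 | ethyl 2-[2-(2-phenylethyl)-1,3-dioxolan-2-yl]acetate | CCOC(=O)CC1(CCc2ccccc2)OCCO1 | intermediate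
16 | 2-[2-(2-phenylethyl)-1,3-dioxolan-2-yl]acetic acid | OC(=O)CC1(CCc2ccccc2)OCCO1 | intermediate
17 | ethoxyethyne | CCOC#C | starting material
18 | 2-[2-(2-phenylethyl)-1,3-dioxolan-2-yl]acetyl chloride (formed in the flask) | ClC(=O)CC1(CCc2ccccc2)OCCO1 | intermediate
19 | 2-[2-(2-phenylethyl)-1,3-dioxolan-2-yl]ethen-1-one (ketene, formed in the flask) | O=C=CC1(CCc2ccccc2)OCCO1 | intermediate
20 | 3-ethoxy-4-[2-(2-phenylethyl)-1,3-dioxolan-2-yl]cyclobut-2-en-1-one (racemic) | CCOC1=CC(=O)C1C1(CCc2ccccc2)OCCO1 | intermediate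
21 | (3Z)-3-ethoxy-4-[2-(2-phenylethyl)-1,3-dioxolan-2-yl]buta-1,3-dien-1-one (vinylketene, formed in the flask) | O=C=C/C(OCC)=C/C1(CCc2ccccc2)OCCO1 | intermediate
22 | tert-butyl (3S)-3-[4-(benzyloxy)phenyl]-3-{3-[(Z)-1-ethoxy-2-[2-(2-phenylethyl)-1,3-dioxolan-2-yl]ethenyl]-4-oxo-2-[(triisopropylsilyl)oxy]cyclobut-1-en-1-yl}propanoate (mixture at the ring carbon, formed in the flask) | CC(C)(C)OC(=O)C[C@@H](c1ccc(OCc2ccccc2)cc1)C1=C(O[Si](C(C)C)(C(C)C)C(C)C)C(/C(OCC)=C/C2(CCc3ccccc3)OCCO2)C1=O | intermediate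
23 | tert-butyl (S)-3-[4-(benzyloxy)phenyl]-3-{5-ethoxy-1-oxo-6-[2-(2-phenylethyl)-1,3-dioxolan-2-yl]-3-[(triisopropylsilyl)oxy]hexa-1,3,5-trien-2-yl}propanoate (dienylketene, formed in the flask) | CC(C)(C)OC(=O)C[C@@H](c1ccc(OCc2ccccc2)cc1)C(=C=O)/C(O[Si](C(C)C)(C(C)C)C(C)C)=C\C(OCC)=C\C1(CCc2ccccc2)OCCO1 | intermediate
24 | tert-butyl (3S)-3-[4-(benzyloxy)phenyl]-3-{4-ethoxy-6-oxo-5-[2-(2-phenylethyl)-1,3-dioxolan-2-yl]-2-[(triisopropylsilyl)oxy]cyclohexa-1,3-dien-1-yl}propanoate (mixture at the ring sp3 carbon, formed in the flask) | CC(C)(C)OC(=O)C[C@@H](c1ccc(OCc2ccccc2)cc1)C1=C(O[Si](C(C)C)(C(C)C)C(C)C)C=C(OCC)C(C2(CCc3ccccc3)OCCO2)C1=O | intermediate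
25 | tert-butyl (S)-3-[4-(benzyloxy)phenyl]-3-{4-ethoxy-2-hydroxy-3-[2-(2-phenylethyl)-1,3-dioxolan-2-yl]-6-[(triisopropylsilyl)oxy]phenyl}propanoate | CC(C)(C)OC(=O)C[C@@H](c1ccc(OCc2ccccc2)cc1)c1c(O[Si](C(C)C)(C(C)C)C(C)C)cc(OCC)c(C2(CCc3ccccc3)OCCO2)c1O | intermediate
26 | (S)-3-[4-(benzyloxy)phenyl]-3-{4-ethoxy-2-hydroxy-3-[2-(2-phenylethyl)-1,3-dioxolan-2-yl]-6-[(triisopropylsilyl)oxy]phenyl}propanoic acid (formed in the flask) | OC(=O)C[C@@H](c1ccc(OCc2ccccc2)cc1)c1c(O[Si](C(C)C)(C(C)C)C(C)C)cc(OCC)c(C2(CCc3ccccc3)OCCO2)c1O | intermediate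
27 | (S)-4-[4-(benzyloxy)phenyl]-7-ethoxy-8-[2-(2-phenylethyl)-1,3-dioxolan-2-yl]-5-[(triisopropylsilyl)oxy]chroman-2-one (formed in the flask) | O=C1C[C@@H](c2ccc(OCc3ccccc3)cc2)c2c(O[Si](C(C)C)(C(C)C)C(C)C)cc(OCC)c(C3(CCc4ccccc4)OCCO3)c2O1 | intermediate
28 | (S)-4-[4-(benzyloxy)phenyl]-7-ethoxy-8-(3-phenylpropanoyl)-5-[(triisopropylsilyl)oxy]chroman-2-one | O=C1C[C@@H](c2ccc(OCc3ccccc3)cc2)c2c(O[Si](C(C)C)(C(C)C)C(C)C)cc(OCC)c(C(=O)CCc3ccccc3)c2O1 | intermediate
29 | (S)-7-hydroxy-4-(4-hydroxyphenyl)-8-(3-phenylpropanoyl)-5-[(triisopropylsilyl)oxy]chroman-2-one | O=C1C[C@@H](c2ccc(O)cc2)c2c(O[Si](C(C)C)(C(C)C)C(C)C)cc(O)c(C(=O)CCc3ccccc3)c2O1 | intermediate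
30 | (S)-5,7-dihydroxy-4-(4-hydroxyphenyl)-8-(3-phenylpropanoyl)chroman-2-one | O=C1C[C@@H](c2ccc(O)cc2)c2c(O)cc(O)c(C(=O)CCc3ccccc3)c2O1 | target

**Step count**

Total: 13 steps. Longest linear sequence: 10 steps (steps 1 to 6, then 10 to 13); the cyclobutenone branch is steps 7 to 9.

**Steps most likely to fail**

Step 10. The alkoxy-stabilised cyclobutenone may open too slowly. At the temperature then needed, the vinylketene could be consumed by acylation of the product phenol and by self-condensation while the siloxyalkyne slowly degrades. The fallback makes the same vinylketene 21 at room temperature by 1,4-dehydrochlorination instead of electrocyclic opening. It sets out from acid 16. Activation with carbonyldiimidazole and C-acylation of the magnesium enolate of potassium ethyl malonate (MgCl2, Et3N, THF) should give ethyl 3-oxo-4-[2-(2-phenylethyl)-1,3-dioxolan-2-yl]butanoate F1. O-Ethylation with Et3OBF4 and i-Pr2NEt in CH2Cl2 should give ethyl (E)-3-ethoxy-4-[2-(2-phenylethyl)-1,3-dioxolan-2-yl]but-2-enoate F2. Hydrolysis with LiOH should give (E)-3-ethoxy-4-[2-(2-phenylethyl)-1,3-dioxolan-2-yl]but-2-enoic acid F3, and 1-chloro-N,N,2-trimethylprop-1-en-1-amine should give (E)-3-ethoxy-4-[2-(2-phenylethyl)-1,3-dioxolan-2-yl]but-2-enoyl chloride F4. Slow addition of Et3N to F4 and siloxyalkyne 12 in PhMe at room temperature, then warming to 80 °C, should generate 21 by γ-deprotonation and loss of chloride and carry it through 22, 23 and 24. The fallback comes back to the route at phenol 25.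

Step 9. β-Elimination of a ketal oxygen from the acylammonium enolate, or dimerisation of the ketene, may outrun the cycloaddition. The fallback generates ketene 19 without base by a photochemical Wolff rearrangement. It sets out from ethane-1,2-diol 14 and ethoxyethyne 17. Commercial ethyl 2-oxo-4-phenylbutanoate F5 is ketalised with 14 (p-TsOH, PhH, reflux) to ethyl 2-(2-phenylethyl)-1,3-dioxolane-2-carboxylate F6. Saponification with LiOH should give 2-(2-phenylethyl)-1,3-dioxolane-2-carboxylic acid F7. The mixed anhydride (i-BuOCOCl, N-methylmorpholine) and then CH2N2 should give 2-diazo-1-[2-(2-phenylethyl)-1,3-dioxolan-2-yl]ethan-1-one F8. Irradiation of F8 (Pyrex filter, CH2Cl2, room temperature) in the presence of 17 should give 19 by migration of the ketal carbon and then the [2+2] adduct. The fallback comes back to the route at cyclobutenone 20.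

Step 6. The amide base or the lithium tert-butoxide formed may enolise the tert-butyl ester, leading to Claisen-type condensation and silylation at carbon, or the oxygen transfer to the acetylide may stall. The fallback carries the carboxyl group through the oxidation as its lithium salt, which does not enolise under these conditions. It sets out from acid 7. K2CO3 in MeOH should give (R)-3-[4-(benzyloxy)phenyl]pent-4-ynoic acid F9. LiN(SiMe3)2 (2 equiv), then t-BuOOLi, then TIPSOTf (2 equiv) should give triisopropylsilyl (S)-3-[4-(benzyloxy)phenyl]-5-[(triisopropylsilyl)oxy]pent-4-ynoate F10. Benzannulation with 20 as in step 10 should give triisopropylsilyl (S)-3-[4-(benzyloxy)phenyl]-3-{4-ethoxy-2-hydroxy-3-[2-(2-phenylethyl)-1,3-dioxolan-2-yl]-6-[(triisopropylsilyl)oxy]phenyl}propanoate F11. The acid of step 11 cleaves the silyl ester, so the fallback comes back to the route at hydroxy acid 26.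

**Further compounds**

F1 | step 10 | ethyl 3-oxo-4-[2-(2-phenylethyl)-1,3-dioxolan-2-yl]butanoate | CCOC(=O)CC(=O)CC1(CCc2ccccc2)OCCO1
F2 | step 10 | ethyl (E)-3-ethoxy-4-[2-(2-phenylethyl)-1,3-dioxolan-2-yl]but-2-enoate | CCOC(=O)/C=C(/OCC)CC1(CCc2ccccc2)OCCO1
F3 | step 10 | (E)-3-ethoxy-4-[2-(2-phenylethyl)-1,3-dioxolan-2-yl]but-2-enoic acid | OC(=O)/C=C(/OCC)CC1(CCc2ccccc2)OCCO1
F4 | step 10 | (E)-3-ethoxy-4-[2-(2-phenylethyl)-1,3-dioxolan-2-yl]but-2-enoyl chloride | ClC(=O)/C=C(/OCC)CC1(CCc2ccccc2)OCCO1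
F5 | step 9 | ethyl 2-oxo-4-phenylbutanoate | CCOC(=O)C(=O)CCc1ccccc1
F6 | step 9 | ethyl 2-(2-phenylethyl)-1,3-dioxolane-2-carboxylate | CCOC(=O)C1(CCc2ccccc2)OCCO1
F7 | step 9 | 2-(2-phenylethyl)-1,3-dioxolane-2-carboxylic acid | OC(=O)C1(CCc2ccccc2)OCCO1
F8 | step 9 | 2-diazo-1-[2-(2-phenylethyl)-1,3-dioxolan-2-yl]ethan-1-one | [N-]=[N+]=CC(=O)C1(CCc2ccccc2)OCCO1
F9 | step 6 | (R)-3-[4-(benzyloxy)phenyl]pent-4-ynoic acid | OC(=O)C[C@@H](c1ccc(OCc2ccccc2)cc1)C#C
F10 | step 6 | triisopropylsilyl (S)-3-[4-(benzyloxy)phenyl]-5-[(triisopropylsilyl)oxy]pent-4-ynoate | CC(C)[Si](C(C)C)(C(C)C)OC(=O)C[C@@H](c1ccc(OCc2ccccc2)cc1)C#CO[Si](C(C)C)(C(C)C)C(C)C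
F11 | step 6 | triisopropylsilyl (S)-3-[4-(benzyloxy)phenyl]-3-{4-ethoxy-2-hydroxy-3-[2-(2-phenylethyl)-1,3-dioxolan-2-yl]-6-[(triisopropylsilyl)oxy]phenyl}propanoate | CC(C)[Si](C(C)C)(C(C)C)OC(=O)C[C@@H](c1ccc(OCc2ccccc2)cc1)c1c(O[Si](C(C)C)(C(C)C)C(C)C)cc(OCC)c(C2(CCc3ccccc3)OCCO2)c1O
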